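**Retrosynthetic overview**
1. The 23-membered ansa ring is closed last, by C–N bond formation: oxidative amidation of quinone C2–H by the C1 primary dienamide, followed by one global deprotection.
2. The dienamide comes from a Heck union (C3–C4) of (Z)-3-iodo-2-methylacrylamide with a C4=C5 vinyl group. The aryl ketone and the 15Z enone come from opening a C13-O/C17 α-methyl-α,β-unsaturated δ-lactone with a 1-lithio-2-naphtholate.
3. Polypropionate: pentan-3-one is the C8–C10 linchpin (anti/Felkin boron aldol to the C11 aldehyde, Ti syn-aldol to the C4–C7 aldehyde, 1,3-anti reduction).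
4. The lactone comes from (S)-Roche ester by BF3-allylstannation (C13, C14) and methacrylate RCM. The C6 tertiary carbinol comes from Pd-catalysed asymmetric etherification of isoprene monoxide.
5. Ring order: naphthalene benzo ring (Diels–Alder/aromatisation), then δ-lactone (RCM, later opened), then dioxane acetonide (protecting ring), then macrolactam.

Assumption: both Roche ester enantiomers, racemic 2-methyl-2-vinyloxirane, the Trost DACH-phenyl ligands and standard Pd/Ru/Cu catalysts count as commercial; a telescoped one-pot operation counts as one step.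
Locants C1–C17 in names of chain compounds are the ansa-chain locants of the target (C1 = amide C=O, C17 = aryl C=O).

**Route**

Step 1
Reactants: 1 3-methylbut-3-en-2-one
Product: 2 tert-butyldimethyl[(3-methylbuta-1,3-dien-2-yl)oxy]silane
Conditions: TBSOTf, Et3N, CH2Cl2, 0 °C
Reagents that add atoms: tert-butyldimethylsilyl triflate, CC(C)(C)[Si](C)(C)OS(=O)(=O)C(F)(F)F
Why: Soft enolisation/O-silylation of a methyl ketone that has only one enolisable position gives the 2-silyloxydiene (silyl enol ether formation).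

Step 2
Reactants: 2 tert-butyldimethyl[(3-methylbuta-1,3-dien-2-yl)oxy]silane; 3 1,4-benzoquinone
Product: 5 tert-butyl[(5,8-dimethoxy-3-methyl-1,4-dihydronaphthalen-2-yl)oxy]dimethylsilane, via Diels–Alder adduct 4 (not isolated)
Conditions: PhMe, rt; then K2CO3, Me2SO4, acetone, reflux
Reagents that add atoms: dimethyl sulfate, COS(=O)(=O)OC
Why: Diels–Alder cycloaddition to the symmetrical quinone gives one regioisomer, and base-mediated enolisation with O-methylation aromatises the enedione ring to the hydroquinone dimethyl ether while the silyl enol ether is retained.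

Step 3
Reactants: 5 tert-butyl[(5,8-dimethoxy-3-methyl-1,4-dihydronaphthalen-2-yl)oxy]dimethylsilane
Product: 7 5,8-dimethoxy-3-methylnaphthalen-2-ol, via naphthyl silyl ether 6 (not isolated)
Conditions: DDQ, PhH, rt; then TBAF, THF, 0 °C
Reagents that add atoms: none
Why: DDQ dehydrogenation of the doubly benzylic/allylic 1,4-dihydronaphthalene is driven by aromatisation, and fluoride then cleaves the aryl silyl ether.

Step 4
Reactants: 7 5,8-dimethoxy-3-methylnaphthalen-2-ol
Product: 8 1-bromo-5,8-dimethoxy-3-methylnaphthalen-2-ol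
Conditions: NBS, i-Pr2NH (cat.), CH2Cl2, −40 °C
Reagents that add atoms: N-bromosuccinimide, O=C1CCC(=O)N1Br
Why: Amine-mediated ortho-bromination (electrophilic aromatic substitution) of a 2-naphthol goes to the α-position C1, the only free ortho site because C3 carries the methyl group.

Step 5
Reactants: 9 (Z)-but-2-ene-1,4-diol
Product: 10 (Z)-4-(tert-butyldimethylsilyloxy)but-2-en-1-ol
Conditions: NaH (1 equiv), THF, 0 °C; TBSCl
Reagents that add atoms: tert-butyldimethylsilyl chloride, CC(C)(C)[Si](C)(C)Cl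
Why: Monosilylation of a symmetrical diol through its sparingly soluble monosodium alkoxide is statistically favoured for the mono-ether.

Step 6
Reactants: 10 (Z)-4-(tert-butyldimethylsilyloxy)but-2-en-1-ol
Product: 12 (Z)-tert-butyldimethyl{[4-(tributylstannyl)but-2-en-1-yl]oxy}silane, via allylic mesylate 11 (not isolated)
Conditions: MsCl, Et3N, THF, −40 °C; then Bu3SnLi (from Bu3SnH + LDA), THF, −78 °C
Reagents that add atoms: tributyltin hydride, CCCC[SnH](CCCC)CCCC
Why: SN2 displacement of a primary allylic sulfonate by the stannyl anion is the standard entry to γ-substituted allylstannanes.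

Step 7
Reactants: 13 rac-2-methyl-2-vinyloxirane; 14 (4-methoxyphenyl)methanol
Product: 15 (R)-2-(4-methoxybenzyloxy)-2-methylbut-3-en-1-ol
Conditions: Pd2(dba)3·CHCl3 (1 mol %), (S,S)-DACH-phenyl Trost ligand (3 mol %; the antipode that delivers the R ether), Et3B (1 mol %), CH2Cl2, rt
Reagents that add atoms: none
Why: Pd-catalysed dynamic kinetic asymmetric allylic etherification, in which both epoxide enantiomers funnel through equilibrating π-allyl complexes and the borate-tethered alkoxide is delivered to the substituted terminus, sets the C6 tertiary ether stereocentre.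

Step 8
Reactants: 15 (R)-2-(4-methoxybenzyloxy)-2-methylbut-3-en-1-ol
Product: 16 (R)-2-(4-methoxybenzyloxy)-2-methylbut-3-enal
Conditions: Dess–Martin periodinane, CH2Cl2, 0 °C → rt
Reagents that add atoms: none
Why: Dess–Martin oxidation of a primary alcohol gives an aldehyde whose quaternary α-carbon cannot epimerise.

Step 9
Reactants: 17 prop-2-yn-1-ol
Product: 18 (Z)-3-iodo-2-methylprop-2-en-1-ol
Conditions: MeMgBr (2.2 equiv), CuI (10 mol %), THF, −10 °C → rt; then I2, −78 → 0 °C
Reagents that add atoms: methylmagnesium bromide, C[Mg]Br; iodine, II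
Why: Alkoxide-directed Cu-catalysed anti-carbomagnesiation gives a chelated vinylmagnesium that is iodinated with retention, fixing I cis to CH2OH.

Step 10
Reactants: 18 (Z)-3-iodo-2-methylprop-2-en-1-ol
Product: 20 (Z)-3-iodo-2-methylprop-2-enoic acid, via (Z)-3-iodo-2-methylprop-2-enal 19 (not isolated)
Conditions: TEMPO (20 mol %), PhI(OAc)2 (2.5 equiv), MeCN/H2O, rt
Reagents that add atoms: water, O
Why: Oxoammonium (TEMPO/BAIB) oxidation in aqueous medium takes the primary alcohol through the aldehyde hydrate to the acid under near-neutral conditions that keep the vinyl iodide geometry.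

Step 11
Reactants: 20 (Z)-3-iodo-2-methylprop-2-enoic acid
Product: 22 (Z)-3-iodo-2-methylprop-2-enamide, via mixed isobutyl carbonic anhydride 21 (not isolated)
Conditions: i-BuOCOCl, N-methylmorpholine, THF, −20 °C; then NH3 (0.5 M in dioxane), −20 → 0 °C
Reagents that add atoms: ammonia, N
Why: Mixed-anhydride amidation at low temperature acylates ammonia faster than it can add to the α-methyl-deactivated β-iodoacrylate.

Step 12
Reactants: 23 methyl (S)-3-hydroxy-2-methylpropanoate
Product: 24 methyl (S)-2-methyl-3-(triethylsilyloxy)propanoate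
Conditions: TESCl, imidazole, CH2Cl2, 0 °C
Reagents that add atoms: chlorotriethylsilane, CC[Si](CC)(CC)Cl
Why: Silylation of the primary alcohol; the Roche ester supplies C12 and the TES ether is later converted directly into the C11 aldehyde.

Step 13
Reactants: 24 methyl (S)-2-methyl-3-(triethylsilyloxy)propanoate
Product: 25 (S)-2-methyl-3-(triethylsilyloxy)propanal
Conditions: DIBAL-H (1.05 equiv), CH2Cl2, −78 °C; Rochelle salt
Reagents that add atoms: none
Why: Low-temperature DIBAL-H half-reduction stops at the stable aluminium hemiacetal and gives the aldehyde without epimerisation.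

Step 14
Reactants: 25 (S)-2-methyl-3-(triethylsilyloxy)propanal; 12 (Z)-tert-butyldimethyl{[4-(tributylstannyl)but-2-en-1-yl]oxy}silane
Product: 26 (2S,3R,4S)-4-[(tert-butyldimethylsilyloxy)methyl]-2-methyl-1-(triethylsilyloxy)hex-5-en-3-ol
Conditions: BF3·OEt2, CH2Cl2, −78 °C
Reagents that add atoms: none
Why: BF3-promoted SE2' allylstannation through an open antiperiplanar transition state gives the 13,14-syn adduct, and Felkin–Anh attack on the non-chelated α-methyl aldehyde gives the 12,13-syn relationship, so C13 and C14 are both set.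

Step 15
Reactants: 26 (2S,3R,4S)-4-[(tert-butyldimethylsilyloxy)methyl]-2-methyl-1-(triethylsilyloxy)hex-5-en-3-ol
Product: 27 (2S,3R,4S)-4-[(tert-butyldimethylsilyloxy)methyl]-2-methyl-1-(triethylsilyloxy)hex-5-en-3-yl 2-methylprop-2-enoate
Conditions: methacryloyl chloride, Et3N, DMAP (cat.), CH2Cl2, 0 °C
Reagents that add atoms: methacryloyl chloride, CC(=C)C(Cl)=O
Why: DMAP-catalysed O-acylation of the only free hydroxyl installs C16, C17 and the 16-methyl group.

Step 16
Reactants: 27 (2S,3R,4S)-4-[(tert-butyldimethylsilyloxy)methyl]-2-methyl-1-(triethylsilyloxy)hex-5-en-3-yl 2-methylprop-2-enoate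
Product: 28 (5S,6R)-5-[(tert-butyldimethylsilyloxy)methyl]-3-methyl-6-[(S)-1-(triethylsilyloxy)propan-2-yl]-5,6-dihydro-2H-pyran-2-one
Conditions: Grubbs II (5 mol %), PhMe (5 mM), 80 °C
Reagents that add atoms: none
Why: Ring-closing metathesis of the methacrylate with the C14 vinyl group forms the six-membered unsaturated lactone, whose ring enforces the cis (15Z) C15=C16 geometry.

Step 17
Reactants: 28 (5S,6R)-5-[(tert-butyldimethylsilyloxy)methyl]-3-methyl-6-[(S)-1-(triethylsilyloxy)propan-2-yl]-5,6-dihydro-2H-pyran-2-one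
Product: 30 (R)-2-{(2S,3S)-3-[(tert-butyldimethylsilyloxy)methyl]-5-methyl-6-oxo-3,6-dihydro-2H-pyran-2-yl}propanal, via primary alcohol 29 (not isolated)
Conditions: IBX (3 equiv), DMSO, rt
Reagents that add atoms: none
Why: IBX in DMSO performs a one-pot oxidative deprotection of the primary TES ether (the TBS ether survives) under base-free conditions, which avoids β-elimination of the β-acyloxy aldehyde.

Step 18
Reactants: 30 (R)-2-{(2S,3S)-3-[(tert-butyldimethylsilyloxy)methyl]-5-methyl-6-oxo-3,6-dihydro-2H-pyran-2-yl}propanal; 31 pentan-3-one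
Product: 33 (5S,6S)-5-[(tert-butyldimethylsilyloxy)methyl]-6-[(2S,3S,4S)-3-hydroxy-4-methyl-5-oxoheptan-2-yl]-3-methyl-5,6-dihydro-2H-pyran-2-one, via (E)-enol dicyclohexylborinate 32 (not isolated)
Conditions: (c-Hex)2BCl, Et3N, Et2O, 0 °C; then 30, −78 → −20 °C; H2O2, pH 7 buffer, MeOH, 0 °C
Reagents that add atoms: none
Why: The E-boron enolate reacts through a Zimmerman–Traxler chair to give the 10,11-anti aldol, and E-enolates add to α-methyl aldehydes with high Felkin selectivity (11,12-syn), so C10 and C11 are set by the C12 centre.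

Step 19
Reactants: 33 (5S,6S)-5-[(tert-butyldimethylsilyloxy)methyl]-6-[(2S,3S,4S)-3-hydroxy-4-methyl-5-oxoheptan-2-yl]-3-methyl-5,6-dihydro-2H-pyran-2-one
Product: 34 (5S,6S)-6-[(2R,3S,4S)-3-(tert-butyldimethylsilyloxy)-4-methyl-5-oxoheptan-2-yl]-5-[(tert-butyldimethylsilyloxy)methyl]-3-methyl-5,6-dihydro-2H-pyran-2-one
Conditions: TBSOTf, 2,6-lutidine, CH2Cl2, −78 °C
Reagents that add atoms: tert-butyldimethylsilyl triflate, CC(C)(C)[Si](C)(C)OS(=O)(=O)C(F)(F)F
Why: Silylation of the β-hydroxy ketone blocks retro-aldol and leaves the ethyl side as the only readily enolisable position.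

Step 20
Reactants: 34 (5S,6S)-6-[(2R,3S,4S)-3-(tert-butyldimethylsilyloxy)-4-methyl-5-oxoheptan-2-yl]-5-[(tert-butyldimethylsilyloxy)methyl]-3-methyl-5,6-dihydro-2H-pyran-2-one; 16 (R)-2-(4-methoxybenzyloxy)-2-methylbut-3-enal
Product: 36 C4–C17 β-hydroxy ketone lactone (6-OPMB; 7-OH; 9-oxo; 11-OTBS; 14-CH2OTBS), via Z-trichlorotitanium enolate 35 (not isolated)
Conditions: TiCl4, i-Pr2NEt, CH2Cl2, −78 °C; then 16, −78 °C
Reagents that add atoms: none
Why: The Z-titanium enolate of an α'-methyl ethyl ketone gives the syn aldol (7,8-syn) on the enolate face dictated by C10 (8,10-syn methyls), and because the aldehyde's quaternary α-carbon (Me versus vinyl) has little facial bias, enolate control should set C7 and C8 while C6 is carried in from 16.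

Step 21
Reactants: 36 C4–C17 β-hydroxy ketone lactone
Product: 37 C4–C17 7,9-anti-diol lactone
Conditions: Me4NBH(OAc)3, MeCN/AcOH, −30 °C
Reagents that add atoms: none
Why: Evans–Saksena reduction delivers hydride intramolecularly from the C7-alkoxyborohydride through a chair and sets C9 1,3-anti to C7 without touching the enoate lactone.

Step 22
Reactants: 37 C4–C17 7,9-anti-diol lactone
Product: 38 C4–C17 7,9-acetonide lactone
Conditions: 2,2-dimethoxypropane, PPTS (cat.), CH2Cl2, rt
Reagents that add atoms: 2,2-dimethoxypropane, COC(C)(C)OC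
Why: Transketalisation protects the only two free hydroxyls as an acid-labile anti-1,3-dioxane, so that no protic group remains for the organolithium step.

Step 23
Reactants: 38 C4–C17 7,9-acetonide lactone; 8 1-bromo-5,8-dimethoxy-3-methylnaphthalen-2-ol
Product: 40 C4–C17 hydroxy Z-enone aryl ketone, via dilithio naphtholate 39 (not isolated)
Conditions: 8 (2.2 equiv), n-BuLi then t-BuLi, THF, −78 °C; then 38, −78 → −40 °C; NH4Cl
Reagents that add atoms: none
Why: O-deprotonation and Br/Li exchange give an aryllithium whose 1,2-addition to the lactone carbonyl stops at the stable lithium hemiketal, and work-up releases the C13 alcohol and the aryl ketone with the Z enone geometry inherited from the ring (acylation of an organolithium by a lactone).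

Step 24
Reactants: 40 C4–C17 hydroxy Z-enone aryl ketone; 22 (Z)-3-iodo-2-methylprop-2-enamide
Product: 41 seco-dienamide (dimethoxynaphthalene)
Conditions: Pd(OAc)2 (10 mol %), Ag2CO3, DMF, 50 °C, dark
Reagents that add atoms: none
Why: Heck vinylation of the terminal alkene (β-hydride elimination is possible only towards the new bond because C6 is quaternary) gives the 4E olefin with retention of the iodide's Z geometry under silver-assisted cationic conditions.

Step 25
Reactants: 41 seco-dienamide (dimethoxynaphthalene)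
Product: 42 seco-dienamide naphthoquinone
Conditions: CAN (5 equiv), MeCN/H2O (4:1), 0 °C
Reagents that add atoms: water, O
Why: Ceric ammonium nitrate effects oxidative demethylation of the 1,4-dimethoxyarene to the quinone and, in the same operation, oxidative cleavage of the tertiary PMB ether; the fully substituted, hydrogen-bonded phenol ring has no free ortho/para position to over-oxidise.

Step 26
Reactants: 42 seco-dienamide naphthoquinone
Product: 44 protected macrolactam (7,9-acetonide; 11-OTBS; 14-CH2OTBS), via amido hydroquinone 43 (not isolated)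
Conditions: Cu(OAc)2 (20 mol %), 1,10-phenanthroline (20 mol %), O2 (1 atm), 4 Å MS, PhMe/MeCN, 1 mM, 60 °C
Reagents that add atoms: none
Why: Proposed new method: macrocyclising aerobic Cu(II)-catalysed dehydrogenative C–H amidation of a 1,4-naphthoquinone by a tethered primary amide, in which acetate-assisted formation of a Cu amidate is followed by conjugate addition of N to quinone C2 (the position β to the C4 carbonyl, favoured because the C1 carbonyl is deactivated by para-conjugation with the C6 phenol/Cu phenolate, and the position that gives the 23-membered ring), tautomerisation to hydroquinone 43 and Cu/O2 reoxidation to the vinylogous-imide quinone, which is too electron-rich to react again; the closest known reactions are Cu-catalysed aerobic oxidative amination of naphthoquinones with amines and Cu-mediated amide N-arylation macrolactamisation.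

Step 27
Reactants: 44 protected macrolactam
Product: 45 CNP0297124.1 (target)
Conditions: HF (48% aq), MeCN, 0 °C → rt
Reagents that add atoms: none
Why: Aqueous HF in acetonitrile removes both TBS ethers and hydrolyses the strained anti-acetonide in one global deprotection that is mild enough for the tertiary allylic alcohol, the dienamide and the quinone.

**Compound list**

1 | 3-methylbut-3-en-2-one | CC(=O)C(C)=C | starting material
2 | tert-butyldimethyl[(3-methylbuta-1,3-dien-2-yl)oxy]silane | C=C(C)C(=C)O[Si](C)(C)C(C)(C)C | intermediate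
3 | 1,4-benzoquinone | O=C1C=CC(=O)C=C1 | starting material
4 | rac-cis-6-(tert-butyldimethylsilyloxy)-7-methyl-4a,5,8,8a-tetrahydronaphthalene-1,4-dione (one enantiomer drawn) | O=C1C=CC(=O)[C@H]2CC(O[Si](C)(C)C(C)(C)C)=C(C)C[C@@H]12 | intermediate
5 | tert-butyl[(5,8-dimethoxy-3-methyl-1,4-dihydronaphthalen-2-yl)oxy]dimethylsilane | COc1ccc(OC)c2c1CC(C)=C(O[Si](C)(C)C(C)(C)C)C2 | intermediate
6 | tert-butyl[(5,8-dimethoxy-3-methylnaphthalen-2-yl)oxy]dimethylsilane | COc1ccc(OC)c2cc(O[Si](C)(C)C(C)(C)C)c(C)cc12 | intermediate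
7 | 5,8-dimethoxy-3-methylnaphthalen-2-ol | COc1ccc(OC)c2cc(O)c(C)cc12 | intermediate
8 | 1-bromo-5,8-dimethoxy-3-methylnaphthalen-2-ol | COc1ccc(OC)c2c(Br)c(O)c(C)cc12 | intermediate
9 | (Z)-but-2-ene-1,4-diol | OC/C=C\CO | starting material
10 | (Z)-4-(tert-butyldimethylsilyloxy)but-2-en-1-ol | OC/C=C\CO[Si](C)(C)C(C)(C)C | intermediate
11 | (Z)-4-(tert-butyldimethylsilyloxy)but-2-en-1-yl methanesulfonate | CS(=O)(=O)OC/C=C\CO[Si](C)(C)C(C)(C)C | intermediate
12 | (Z)-tert-butyldimethyl{[4-(tributylstannyl)but-2-en-1-yl]oxy}silane | CCCC[Sn](CCCC)(CCCC)C/C=C\CO[Si](C)(C)C(C)(C)C | intermediate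
13 | rac-2-methyl-2-vinyloxirane | CC1(C=C)CO1 | starting material
14 | (4-methoxyphenyl)methanol | COc1ccc(CO)cc1 | starting material
15 | (R)-2-(4-methoxybenzyloxy)-2-methylbut-3-en-1-ol | C=C[C@@](C)(OCc1ccc(OC)cc1)CO | intermediate
16 | (R)-2-(4-methoxybenzyloxy)-2-methylbut-3-enal | C=C[C@@](C)(OCc1ccc(OC)cc1)C=O | intermediate
17 | prop-2-yn-1-ol | OCC#C | starting material
18 | (Z)-3-iodo-2-methylprop-2-en-1-ol | OC/C(C)=C\I | intermediate
19 | (Z)-3-iodo-2-methylprop-2-enal | O=C/C(C)=C\I | intermediate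
20 | (Z)-3-iodo-2-methylprop-2-enoic acid | OC(=O)/C(C)=C\I | intermediate
21 | (Z)-3-iodo-2-methylprop-2-enoic isobutyl carbonic anhydride | CC(C)COC(=O)OC(=O)/C(C)=C\I | intermediate
22 | (Z)-3-iodo-2-methylprop-2-enamide | NC(=O)/C(C)=C\I | intermediate
23 | methyl (S)-3-hydroxy-2-methylpropanoate | OC[C@H](C)C(=O)OC | starting material
24 | methyl (S)-2-methyl-3-(triethylsilyloxy)propanoate | CC[Si](CC)(CC)OC[C@H](C)C(=O)OC | intermediate
25 | (S)-2-methyl-3-(triethylsilyloxy)propanal | CC[Si](CC)(CC)OC[C@H](C)C=O | intermediate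
26 | (2S,3R,4S)-4-[(tert-butyldimethylsilyloxy)methyl]-2-methyl-1-(triethylsilyloxy)hex-5-en-3-ol | CC[Si](CC)(CC)OC[C@H](C)[C@@H](O)[C@H](CO[Si](C)(C)C(C)(C)C)C=C | intermediate
27 | (2S,3R,4S)-4-[(tert-butyldimethylsilyloxy)methyl]-2-methyl-1-(triethylsilyloxy)hex-5-en-3-yl 2-methylprop-2-enoate | CC[Si](CC)(CC)OC[C@H](C)[C@@H](OC(=O)C(C)=C)[C@H](CO[Si](C)(C)C(C)(C)C)C=C | intermediate
28 | (5S,6R)-5-[(tert-butyldimethylsilyloxy)methyl]-3-methyl-6-[(S)-1-(triethylsilyloxy)propan-2-yl]-5,6-dihydro-2H-pyran-2-one | CC[Si](CC)(CC)OC[C@H](C)[C@@H](O1)[C@H](CO[Si](C)(C)C(C)(C)C)C=C(C)C1=O | intermediate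
29 | (5S,6R)-5-[(tert-butyldimethylsilyloxy)methyl]-6-[(S)-1-hydroxypropan-2-yl]-3-methyl-5,6-dihydro-2H-pyran-2-one | OC[C@H](C)[C@@H](O1)[C@H](CO[Si](C)(C)C(C)(C)C)C=C(C)C1=O | intermediate
30 | (R)-2-{(2S,3S)-3-[(tert-butyldimethylsilyloxy)methyl]-5-methyl-6-oxo-3,6-dihydro-2H-pyran-2-yl}propanal | O=C[C@H](C)[C@@H](O1)[C@H](CO[Si](C)(C)C(C)(C)C)C=C(C)C1=O | intermediate
31 | pentan-3-one | CCC(=O)CC | starting material
32 | (E)-pent-2-en-3-yl dicyclohexylborinate | C/C=C(/OB(C1CCCCC1)C1CCCCC1)CC | intermediate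
33 | (5S,6S)-5-[(tert-butyldimethylsilyloxy)methyl]-6-[(2S,3S,4S)-3-hydroxy-4-methyl-5-oxoheptan-2-yl]-3-methyl-5,6-dihydro-2H-pyran-2-one | CCC(=O)[C@@H](C)[C@@H](O)[C@H](C)[C@@H](O1)[C@H](CO[Si](C)(C)C(C)(C)C)C=C(C)C1=O | intermediate
34 | (5S,6S)-6-[(2R,3S,4S)-3-(tert-butyldimethylsilyloxy)-4-methyl-5-oxoheptan-2-yl]-5-[(tert-butyldimethylsilyloxy)methyl]-3-methyl-5,6-dihydro-2H-pyran-2-one | CCC(=O)[C@@H](C)[C@@H](O[Si](C)(C)C(C)(C)C)[C@H](C)[C@@H](O1)[C@H](CO[Si](C)(C)C(C)(C)C)C=C(C)C1=O | intermediate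
35 | Z-trichlorotitanium enolate of 34 (C8=C9; O-Ti cis to the C8 methyl) | C/C=C(\O[Ti](Cl)(Cl)Cl)[C@@H](C)[C@@H](O[Si](C)(C)C(C)(C)C)[C@H](C)[C@@H](O1)[C@H](CO[Si](C)(C)C(C)(C)C)C=C(C)C1=O | intermediate
36 | (5S,6S)-6-[(2R,3S,4S,6R,7R,8R)-3-(tert-butyldimethylsilyloxy)-7-hydroxy-8-(4-methoxybenzyloxy)-4,6,8-trimethyl-5-oxodec-9-en-2-yl]-5-[(tert-butyldimethylsilyloxy)methyl]-3-methyl-5,6-dihydro-2H-pyran-2-one | C=C[C@@](C)(OCc1ccc(OC)cc1)[C@H](O)[C@@H](C)C(=O)[C@@H](C)[C@@H](O[Si](C)(C)C(C)(C)C)[C@H](C)[C@@H](O2)[C@H](CO[Si](C)(C)C(C)(C)C)C=C(C)C2=O | intermediate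
37 | (5S,6S)-6-[(2R,3R,4R,5R,6S,7R,8R)-3-(tert-butyldimethylsilyloxy)-5,7-dihydroxy-8-(4-methoxybenzyloxy)-4,6,8-trimethyldec-9-en-2-yl]-5-[(tert-butyldimethylsilyloxy)methyl]-3-methyl-5,6-dihydro-2H-pyran-2-one | C=C[C@@](C)(OCc1ccc(OC)cc1)[C@H](O)[C@@H](C)[C@@H](O)[C@@H](C)[C@@H](O[Si](C)(C)C(C)(C)C)[C@H](C)[C@@H](O2)[C@H](CO[Si](C)(C)C(C)(C)C)C=C(C)C2=O | intermediate
38 | 7,9-O-isopropylidene derivative of 37: C4–C17 chain with C4=C5 vinyl, 6-OPMB, 7,9-acetonide, 11-OTBS, 14-CH2OTBS and C13-O/C17 unsaturated δ-lactone; (6R,7R,8S,9R,10R,11R,12R,13S,14S) | C=C[C@@](C)(OCc1ccc(OC)cc1)[C@H](O3)[C@@H](C)[C@@H](OC3(C)C)[C@@H](C)[C@@H](O[Si](C)(C)C(C)(C)C)[C@H](C)[C@@H](O2)[C@H](CO[Si](C)(C)C(C)(C)C)C=C(C)C2=O | intermediate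
39 | lithium 1-lithio-5,8-dimethoxy-3-methylnaphthalen-2-olate | COc1ccc(OC)c2c([Li])c(O[Li])c(C)cc12 | intermediate
40 | C4–C17 chain as in 38 with the lactone opened: free 13-OH and (15Z)-16-methyl enone whose C17 carbonyl carries 2-hydroxy-5,8-dimethoxy-3-methylnaphthalen-1-yl; (6R,7R,8S,9R,10R,11S,12R,13S,14S,15Z) | C=C[C@@](C)(OCc1ccc(OC)cc1)[C@H](O3)[C@@H](C)[C@@H](OC3(C)C)[C@@H](C)[C@@H](O[Si](C)(C)C(C)(C)C)[C@H](C)[C@@H](O)[C@H](CO[Si](C)(C)C(C)(C)C)/C=C(/C)C(=O)c2c(O)c(C)cc4c(OC)ccc(OC)c24 | intermediate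
41 | C1–C17 seco compound: (2Z,4E)-2-methyl-dienamide (C1 CONH2) attached to 40's chain; 6-OPMB, 7,9-acetonide, 11-OTBS, 13-OH, 14-CH2OTBS, dimethoxynaphthol ketone; (2Z,4E,6R,7R,8S,9R,10R,11S,12R,13S,14S,15Z) | C/C(C(N)=O)=C/C=C/[C@@](C)(OCc1ccc(OC)cc1)[C@H](O3)[C@@H](C)[C@@H](OC3(C)C)[C@@H](C)[C@@H](O[Si](C)(C)C(C)(C)C)[C@H](C)[C@@H](O)[C@H](CO[Si](C)(C)C(C)(C)C)/C=C(/C)C(=O)c2c(O)c(C)cc4c(OC)ccc(OC)c24 | intermediate
42 | as 41 but with free 6-OH and the arene oxidised to 6-hydroxy-7-methyl-1,4-naphthoquinon-5-yl (C2-H, C3-H); same descriptors | C/C(C(N)=O)=C/C=C/[C@@](C)(O)[C@H](O3)[C@@H](C)[C@@H](OC3(C)C)[C@@H](C)[C@@H](O[Si](C)(C)C(C)(C)C)[C@H](C)[C@@H](O)[C@H](CO[Si](C)(C)C(C)(C)C)/C=C(/C)C(=O)c2c(O)c(C)cc4c2C(=O)C=CC4=O | intermediate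
43 | macrocyclic 2-amido-1,4-dihydroxynaphthalene (hydroquinone form of 44) | C/C1=C/C=C/[C@@](C)(O)[C@H](O3)[C@@H](C)[C@@H](OC3(C)C)[C@@H](C)[C@@H](O[Si](C)(C)C(C)(C)C)[C@H](C)[C@@H](O)[C@H](CO[Si](C)(C)C(C)(C)C)/C=C(/C)C(=O)c2c(O)c(C)cc4c(O)c(NC1=O)cc(O)c24 | intermediate
44 | target macrolactam carrying 7,9-O-isopropylidene, 11-O-TBS and 14-CH2O-TBS; (2Z,4E,6R,7R,8S,9R,10R,11S,12R,13S,14S,15Z) | C/C1=C/C=C/[C@@](C)(O)[C@H](O3)[C@@H](C)[C@@H](OC3(C)C)[C@@H](C)[C@@H](O[Si](C)(C)C(C)(C)C)[C@H](C)[C@@H](O)[C@H](CO[Si](C)(C)C(C)(C)C)/C=C(/C)C(=O)c2c(O)c(C)cc4c2C(=O)C=C(NC1=O)C4=O | intermediate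
45 | CNP0297124.1; (2Z,4E,6R,7R,8S,9S,10S,11S,12R,13S,14S,15Z) | C/C1=C/C=C/[C@@](C)(O)[C@H](O)[C@@H](C)[C@@H](O)[C@@H](C)[C@@H](O)[C@H](C)[C@@H](O)[C@H](CO)/C=C(/C)C(=O)c2c(O)c(C)cc3c2C(=O)C=C(NC1=O)C3=O | target

**Totals and risks**

Total step count: 27. Longest linear sequence: 16 steps (steps 12–27 from Roche ester 23; equally steps 5, 6, 14–27 from diol 9).

The three steps most likely to fail:

1. Step 26 (the proposed macrocyclising C–H amidation). The amide may be too weak a nucleophile, C3 attack or oligomerisation may compete, and the ortho-acylphenol may sequester copper. Fallback with known chemistry: set out from 40 and run the Heck coupling of step 24 with acid 20 in place of amide 22 to give the seco dienoic acid F4. Oxidise with CAN as in step 25 to the quinone acid F5. Aminate the quinone with NaN3 in AcOH/THF/H2O (azide conjugate addition and loss of N2) to the 2-aminoquinone acid F6. Close the ring by macrolactamisation: Na2S2O4 reduction to the nucleophilic aminohydroquinone in situ, 2-chloro-1-methylpyridinium iodide/Et3N at 1 mM, then air re-oxidation. This returns to the route at 44.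

2. Step 23 (dilithio naphtholate plus unsaturated lactone). The hindered aryllithium may deprotonate the γ-position (C14) or add in a conjugate sense. Fallback: set out from 38, reduce the lactone with DIBAL-H at −78 °C to the lactol F1, and add dianion 39 to its ring-opened (Z)-hydroxy-enal form to give the C17 carbinol F2 as an epimer mixture. Oxidise the benzylic/allylic alcohol selectively with MnO2 to return to the route at 40.

3. Step 24 (Heck coupling). The Z-iodoacrylamide may isomerise and insertion at the neopentylic vinyl group may be slow. Fallback: set out from 40 and carry out cross-metathesis with vinylboronic acid pinacol ester (Hoveyda–Grubbs II, CH2Cl2, 40 °C) to the (E)-alkenyl pinacol boronate F3. Couple F3 with iodide 22 by Suzuki–Miyaura reaction (Pd(PPh3)4, TlOEt, THF/H2O, rt), which is stereoretentive for both partners and returns to the route at 41.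

Further compounds
F1 | step 23 | C17 lactol of 38 (anomer mixture) | C=C[C@@](C)(OCc1ccc(OC)cc1)[C@H](O3)[C@@H](C)[C@@H](OC3(C)C)[C@@H](C)[C@@H](O[Si](C)(C)C(C)(C)C)[C@H](C)[C@@H](O2)[C@H](CO[Si](C)(C)C(C)(C)C)C=C(C)C2O
F2 | step 23 | C17 carbinol of 40 (13,17-diol, C17 epimer mixture) | C=C[C@@](C)(OCc1ccc(OC)cc1)[C@H](O3)[C@@H](C)[C@@H](OC3(C)C)[C@@H](C)[C@@H](O[Si](C)(C)C(C)(C)C)[C@H](C)[C@@H](O)[C@H](CO[Si](C)(C)C(C)(C)C)/C=C(/C)C(O)c2c(O)c(C)cc4c(OC)ccc(OC)c24
F3 | step 24 | (E)-C4 alkenyl pinacol boronate of 40 | CC1(C)OB(OC1(C)C)/C=C/[C@@](C)(OCc1ccc(OC)cc1)[C@H](O3)[C@@H](C)[C@@H](OC3(C)C)[C@@H](C)[C@@H](O[Si](C)(C)C(C)(C)C)[C@H](C)[C@@H](O)[C@H](CO[Si](C)(C)C(C)(C)C)/C=C(/C)C(=O)c2c(O)c(C)cc4c(OC)ccc(OC)c24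
F4 | step 26 | seco (2Z,4E)-dienoic acid analogue of 41 | C/C(C(O)=O)=C/C=C/[C@@](C)(OCc1ccc(OC)cc1)[C@H](O3)[C@@H](C)[C@@H](OC3(C)C)[C@@H](C)[C@@H](O[Si](C)(C)C(C)(C)C)[C@H](C)[C@@H](O)[C@H](CO[Si](C)(C)C(C)(C)C)/C=C(/C)C(=O)c2c(O)c(C)cc4c(OC)ccc(OC)c24
F5 | step 26 | seco dienoic acid naphthoquinone (acid analogue of 42) | C/C(C(O)=O)=C/C=C/[C@@](C)(O)[C@H](O3)[C@@H](C)[C@@H](OC3(C)C)[C@@H](C)[C@@H](O[Si](C)(C)C(C)(C)C)[C@H](C)[C@@H](O)[C@H](CO[Si](C)(C)C(C)(C)C)/C=C(/C)C(=O)c2c(O)c(C)cc4c2C(=O)C=CC4=O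
F6 | step 26 | 2-amino-1,4-naphthoquinone seco acid | C/C(C(O)=O)=C/C=C/[C@@](C)(O)[C@H](O3)[C@@H](C)[C@@H](OC3(C)C)[C@@H](C)[C@@H](O[Si](C)(C)C(C)(C)C)[C@H](C)[C@@H](O)[C@H](CO[Si](C)(C)C(C)(C)C)/C=C(/C)C(=O)c2c(O)c(C)cc4c2C(=O)C=C(N)C4=O
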